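**Retrosynthetic overview**
1. Target ⇒ last-step esterification of the primary (neopentyl) alcohol of the bicyclic diol with the C18 acyl chloride.
2. Oxolane ring (formed last) ⇒ C–O bond at the tetrasubstituted carbon by a Pd-catalysed, stereoconvergent 5-exo cycloetherification of a hydroxy dienyl epoxide, which also frees the CH2OH group.
3. Dienyl epoxide ⇒ sulfonium-ylide methylene transfer to a dienone, itself made by opening a trans-fused cyclononene γ-lactone with a dienyllithium.
4. Nine-membered ring (formed second) ⇒ Z-selective ring-closing metathesis of a trans-3,4-disubstituted γ-lactone; lactone ring (first, later opened) ⇒ Rh-catalysed asymmetric conjugate alkenylation of a butenolide, then trans α-alkylation.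
5. Alkylating side chain ⇒ chiral-pool monoterpene tertiary alcohol, shortened by ozonolysis and alkoxy-radical β-fragmentation.

Assumption: (S)-(+)-linalool 1 of high enantiomeric purity is taken as a purchasable chiral-pool material; the ligand antipode written in step 6 is the one expected to be matched and would be confirmed by one control run with the other antipode; in step 12 the ligand enantiomer that furnishes 22 would be chosen by one trial run with each.

**Step 1**
Reactants: 1 (S)-(+)-linalool, (3S)-3,7-dimethylocta-1,6-dien-3-ol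
Product: 2 (5S)-5-ethenyl-5-methyloxolan-2-ol (lactol, both anomers)
Conditions: O3 (1.0 equiv, Sudan Red 7B end-point), CH2Cl2, −78 °C; then Me2S, −78 °C → rt
Reagents that add atoms: ozone, [O-][O+]=O
Why: Chemoselective ozonolysis cleaves the electron-rich trisubstituted alkene well before the vinyl group, and the hydroxy aldehyde closes to the lactol; the carbinol stereocentre is untouched.

**Step 2**
Reactants: 2 (5S)-5-ethenyl-5-methyloxolan-2-ol
Product: 4 (3S)-5-iodo-3-methylpent-1-en-3-ol, via iodo formate 3 (not isolated)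
Conditions: PhI(OAc)2 (1.2 equiv), I2 (1.0 equiv), cyclohexane/CH2Cl2, tungsten-lamp irradiation, 25 °C; then KHCO3, MeOH, 0 °C
Reagents that add atoms: iodine, II
Why: Suárez hypoiodite reaction (alkoxy-radical β-fragmentation): the anomeric alkoxy radical cleaves the adjacent C–C bond to a formate and a primary radical that iodine traps, and mild methanolysis removes the tertiary formate without touching the stereocentre.

**Step 3**
Reactants: 4 (3S)-5-iodo-3-methylpent-1-en-3-ol
Product: 5 {[(3S)-5-iodo-3-methylpent-1-en-3-yl]oxy}(trimethyl)silane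
Conditions: Me3SiCl, imidazole, DMF, 0 °C → rt
Reagents that add atoms: chlorotrimethylsilane, C[Si](C)(C)Cl
Why: Silylation of the tertiary alcohol prevents proton quench and oxetane formation during the enolate alkylation.

**Step 4**
Reactants: 6 2,3-dibromoprop-1-ene; 7 vinylmagnesium bromide
Product: 8 2-bromopenta-1,4-diene
Conditions: CuI (5 mol %), THF, −10 °C → rt
Reagents that add atoms: none
Why: Copper-catalysed allylic substitution of the allylic bromide by the vinyl Grignard reagent (SN2 and SN2′ give the same product); the vinylic C–Br bond is inert.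

**Step 5**
Reactants: 8 2-bromopenta-1,4-diene
Product: 10 4,4,5,5-tetramethyl-2-(penta-1,4-dien-2-yl)-1,3,2-dioxaborolane, via Grignard reagent 9 (not isolated)
Conditions: Mg turnings, THF, 40 °C; then 2-isopropoxy-4,4,5,5-tetramethyl-1,3,2-dioxaborolane, −78 °C → rt; aq. NH4Cl
Reagents that add atoms: 2-isopropoxy-4,4,5,5-tetramethyl-1,3,2-dioxaborolane, CC(C)OB1OC(C)(C)C(C)(C)O1
Why: Grignard formation from the vinylic bromide and electrophilic borylation give the alkenylboronate needed for rhodium transmetallation.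

**Step 6**
Reactants: 11 furan-2(5H)-one; 10 4,4,5,5-tetramethyl-2-(penta-1,4-dien-2-yl)-1,3,2-dioxaborolane
Product: 12 (4R)-4-(penta-1,4-dien-2-yl)oxolan-2-one
Conditions: [Rh(cod)Cl]2 (2.5 mol %), (R)-BINAP (6 mol %), K3PO4 (0.5 equiv), 1,4-dioxane/H2O 10:1, 50 °C
Reagents that add atoms: none
Why: Hayashi–Miyaura asymmetric conjugate addition: the (R)-BINAP–Rh alkenyl species inserts the butenolide on one enantioface (sense assigned by analogy with cyclic enones and six-membered lactones), creating the (R) centre that becomes C3a of the target.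

**Step 7**
Reactants: 12 (4R)-4-(penta-1,4-dien-2-yl)oxolan-2-one; 5 {[(3S)-5-iodo-3-methylpent-1-en-3-yl]oxy}(trimethyl)silane
Product: 15 (3S,4R)-3-[(3S)-3-hydroxy-3-methylpent-4-en-1-yl]-4-(penta-1,4-dien-2-yl)oxolan-2-one, via lithium enolate 13 (not isolated), via silyl ether 14 (not isolated)
Conditions: LiN(iPr)2 (1.05 equiv), THF, −78 °C; 5 (1.3 equiv), DMPU, −78 → −30 °C; then 1 M HCl, THF, 0 °C
Reagents that add atoms: none
Why: Lactone enolate SN2 alkylation: the iodide approaches anti to the C4 alkenyl group, giving the trans-3,4 lactone (new (S) centre, future C10a), and the acidic work-up unmasks the tertiary alcohol that accelerates the metathesis.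

**Step 8**
Reactants: 15 (3S,4R)-3-[(3S)-3-hydroxy-3-methylpent-4-en-1-yl]-4-(penta-1,4-dien-2-yl)oxolan-2-one
Product: 16 (3aR,6Z,8S,10aS)-8-hydroxy-8-methyl-4-methylidene-3,3a,4,5,8,9,10,10a-octahydro-1H-cyclonona[c]furan-1-one
Conditions: second-generation Grubbs catalyst RuCl2(=CHPh)(PCy3)(H2IMes) (10 mol %, two portions), 1,4-benzoquinone (20 mol %), CH2Cl2 (1 mM), 40 °C
Reagents that add atoms: none
Why: Ring-closing metathesis: the carbene loads at the unhindered allyl terminus, whose only cyclisation partner is the hydroxyl-activated carbinol vinyl group; the nine-membered ring accommodates only the Z alkene, the trans-lactone holds both chains pseudo-equatorial, and no stereocentre is touched.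

**Step 9**
Reactants: 17 3-methylbut-2-enal
Product: 18 (1E)-1-iodo-4-methylpenta-1,3-diene
Conditions: CrCl2 (6 equiv), CHI3 (2 equiv), THF, 0 °C, dark
Reagents that add atoms: iodoform, IC(I)I
Why: Takai olefination: the geminal dichromium species adds to the aldehyde and eliminates anti-periplanar to give the E vinyl iodide.

**Step 10**
Reactants: 16 (3aR,6Z,8S,10aS)-8-hydroxy-8-methyl-4-methylidene-3,3a,4,5,8,9,10,10a-octahydro-1H-cyclonona[c]furan-1-one; 18 (1E)-1-iodo-4-methylpenta-1,3-diene
Product: 20 (2E)-1-[(1S,2R,5Z,7S)-7-hydroxy-2-(hydroxymethyl)-7-methyl-3-methylidenecyclonon-5-en-1-yl]-5-methylhexa-2,4-dien-1-one, via dienyllithium 19 (not isolated)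
Conditions: 18 (2.4 equiv), t-BuLi (4.8 equiv), Et2O, −78 °C; then 16, THF, −78 °C, 1 h; aq. NH4Cl at −78 °C
Reagents that add atoms: none
Why: Iodine–lithium exchange then addition of the alkenyllithium to the lactone stops at the ketone stage because the lithium hemiketal is stable at −78 °C (one extra equivalent is consumed by the tertiary hydroxyl); the E geometry is retained and the cold buffered quench avoids epimerisation next to the ketone.

**Step 11**
Reactants: 20 (2E)-1-[(1S,2R,5Z,7S)-7-hydroxy-2-(hydroxymethyl)-7-methyl-3-methylidenecyclonon-5-en-1-yl]-5-methylhexa-2,4-dien-1-one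
Product: 21 (1S,2Z,6R,7S)-6-(hydroxymethyl)-1-methyl-5-methylidene-7-{2-[(1E)-4-methylpenta-1,3-dien-1-yl]oxiran-2-yl}cyclonon-2-en-1-ol (both epimers at the oxirane carbon)
Conditions: Me3S+ I− (3.0 equiv), n-BuLi (2.9 equiv), THF, −10 °C; then 20, −10 → 0 °C; filtration through basic alumina, used crude
Reagents that add atoms: trimethylsulfonium iodide, C[S+](C)C.[I-]
Why: Corey–Chaykovsky epoxidation: dimethylsulfonium methylide adds 1,2 to the dienone and closes to the oxirane; the new centre forms without control, which the next step is designed to make irrelevant.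

**Step 12**
Reactants: 21 (1S,2Z,6R,7S)-6-(hydroxymethyl)-1-methyl-5-methylidene-7-{2-[(1E)-4-methylpenta-1,3-dien-1-yl]oxiran-2-yl}cyclonon-2-en-1-ol
Product: 22 (1R,3aR,6Z,8S,10aS)-1-(hydroxymethyl)-8-methyl-4-methylidene-1-[(1E)-4-methylpenta-1,3-dien-1-yl]-3,3a,4,5,8,9,10,10a-octahydro-1H-cyclonona[c]furan-8-ol
Conditions: Pd2(dba)3·CHCl3 (2.5 mol %), DACH-phenyl Trost ligand (7.5 mol %, using the enantiomer that gives the (1R) centre), n-Bu4NCl (10 mol %), CH2Cl2 (0.02 M), 0 °C → rt
Reagents that add atoms: none
Why: Proposed new method: zerovalent palladium ionises both epimers of the tertiary dienyl epoxide, with inversion, to zwitterionic η3-pentadienyl–Pd alkoxides; these should interconvert faster than they cyclise because Pd can slide (η3–η1–η3) to the CMe2 terminus, whose two identical methyl groups allow rotation and return on the opposite face (chloride accelerates this); the liberated alkoxide deprotonates the primary hydroxyl, and the chiral pocket lets only one diastereomeric complex undergo anti 5-exo C–O attack at the tertiary terminus (Curtin–Hammett), so one configuration at the new tetrasubstituted C–O stereocentre (dienyl cis to H-10a, E alkene from the syn,syn-allyl) results from the epimer mixture; the closest known reaction types are the Pd-catalysed dynamic kinetic asymmetric addition of alcohols to isoprene monoxide (Tsuji–Trost allylic etherification giving tertiary ethers) and the Pd-catalysed cyclisation of hydroxy vinyl epoxides to 2-vinyl oxolanes, and what is new is the dienyl epoxide, the face exchange through the remote terminus and catalyst control in a stereochemically dense substrate.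

**Step 13**
Reactants: 22 (1R,3aR,6Z,8S,10aS)-1-(hydroxymethyl)-8-methyl-4-methylidene-1-[(1E)-4-methylpenta-1,3-dien-1-yl]-3,3a,4,5,8,9,10,10a-octahydro-1H-cyclonona[c]furan-8-ol; 23 octadecanoyl chloride
Product: 24 [(1R,3aR,6Z,8S,10aS)-8-hydroxy-8-methyl-4-methylidene-1-[(1E)-4-methylpenta-1,3-dien-1-yl]-3,3a,4,5,8,9,10,10a-octahydro-1H-cyclonona[c]furan-1-yl]methyl octadecanoate (CNP0274030.1)
Conditions: 23 (1.1 equiv), pyridine, DMAP (5 mol %), CH2Cl2, 0 °C
Reagents that add atoms: none
Why: DMAP-catalysed acylation: only the primary alcohol reacts, the tertiary allylic alcohol is inert under these conditions, and the base buffers the acid-labile tertiary dienyl ether.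

**Compound list**
1 | (S)-(+)-linalool, (3S)-3,7-dimethylocta-1,6-dien-3-ol | CC(C)=CCC[C@](C)(O)C=C | starting material
2 | (5S)-5-ethenyl-5-methyloxolan-2-ol (both anomers) | OC1CC[C@@](C)(C=C)O1 | intermediate
3 | (3S)-5-iodo-3-methylpent-1-en-3-yl formate | ICC[C@](C)(OC=O)C=C | intermediate
4 | (3S)-5-iodo-3-methylpent-1-en-3-ol | ICC[C@](C)(O)C=C | intermediate
5 | {[(3S)-5-iodo-3-methylpent-1-en-3-yl]oxy}(trimethyl)silane | ICC[C@](C)(O[Si](C)(C)C)C=C | intermediate
6 | 2,3-dibromoprop-1-ene | BrCC(Br)=C | starting material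
7 | vinylmagnesium bromide | C=C[Mg]Br | starting material
8 | 2-bromopenta-1,4-diene | C=CCC(Br)=C | intermediate
9 | (penta-1,4-dien-2-yl)magnesium bromide | C=CCC(=C)[Mg]Br | intermediate
10 | 4,4,5,5-tetramethyl-2-(penta-1,4-dien-2-yl)-1,3,2-dioxaborolane | C=CCC(=C)B1OC(C)(C)C(C)(C)O1 | intermediate
11 | furan-2(5H)-one | O=C1OCC=C1 | starting material
12 | (4R)-4-(penta-1,4-dien-2-yl)oxolan-2-one | O=C1C[C@H](C(=C)CC=C)CO1 | intermediate
13 | lithium (4R)-4-(penta-1,4-dien-2-yl)-4,5-dihydrofuran-2-olate | [Li]OC1=C[C@H](C(=C)CC=C)CO1 | intermediate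
14 | (3S,4R)-3-{(3S)-3-methyl-3-[(trimethylsilyl)oxy]pent-4-en-1-yl}-4-(penta-1,4-dien-2-yl)oxolan-2-one | O=C1[C@@H](CC[C@](C)(O[Si](C)(C)C)C=C)[C@H](C(=C)CC=C)CO1 | intermediate
15 | (3S,4R)-3-[(3S)-3-hydroxy-3-methylpent-4-en-1-yl]-4-(penta-1,4-dien-2-yl)oxolan-2-one | O=C1[C@@H](CC[C@](C)(O)C=C)[C@H](C(=C)CC=C)CO1 | intermediate
16 | (3aR,6Z,8S,10aS)-8-hydroxy-8-methyl-4-methylidene-3,3a,4,5,8,9,10,10a-octahydro-1H-cyclonona[c]furan-1-one (trans-fused) | C=C1C/C=C\[C@@](C)(O)CC[C@H]2[C@H]1COC2=O | intermediate
17 | 3-methylbut-2-enal | CC(C)=CC=O | starting material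
18 | (1E)-1-iodo-4-methylpenta-1,3-diene | I/C=C/C=C(C)C | intermediate
19 | [(1E)-4-methylpenta-1,3-dien-1-yl]lithium | [Li]/C=C/C=C(C)C | intermediate
20 | (2E)-1-[(1S,2R,5Z,7S)-7-hydroxy-2-(hydroxymethyl)-7-methyl-3-methylidenecyclonon-5-en-1-yl]-5-methylhexa-2,4-dien-1-one | C=C1C/C=C\[C@@](C)(O)CC[C@H](C(=O)/C=C/C=C(C)C)[C@H]1CO | intermediate
21 | (1S,2Z,6R,7S)-6-(hydroxymethyl)-1-methyl-5-methylidene-7-{2-[(1E)-4-methylpenta-1,3-dien-1-yl]oxiran-2-yl}cyclonon-2-en-1-ol (both oxirane epimers) | C=C1C/C=C\[C@@](C)(O)CC[C@H](C2(/C=C/C=C(C)C)CO2)[C@H]1CO | intermediate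
22 | (1R,3aR,6Z,8S,10aS)-1-(hydroxymethyl)-8-methyl-4-methylidene-1-[(1E)-4-methylpenta-1,3-dien-1-yl]-3,3a,4,5,8,9,10,10a-octahydro-1H-cyclonona[c]furan-8-ol | C=C1C/C=C\[C@@](C)(O)CC[C@H]2[C@H]1CO[C@@]2(/C=C/C=C(C)C)CO | intermediate
23 | octadecanoyl chloride (stearoyl chloride) | CCCCCCCCCCCCCCCCCC(=O)Cl | starting material
24 | [(1R,3aR,6Z,8S,10aS)-8-hydroxy-8-methyl-4-methylidene-1-[(1E)-4-methylpenta-1,3-dien-1-yl]-3,3a,4,5,8,9,10,10a-octahydro-1H-cyclonona[c]furan-1-yl]methyl octadecanoate | C=C1C/C=C\[C@@](C)(O)CC[C@H]2[C@H]1CO[C@@]2(/C=C/C=C(C)C)COC(=O)CCCCCCCCCCCCCCCCC | target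

**Totals**
Total steps: 13. Longest linear sequence: 9 (steps 1–3, 7, 8, 10–13; the branch through steps 4–6 is equally long).

**Steps most likely to fail**

Step 2 (radical fragmentation). The hypoiodite may add to the vinyl group, or the lactol may simply be oxidised to the lactone. The fallback sets out from 1 and comes back at 5, replacing the radical cleavage by a stepwise ionic one-carbon degradation. Silylation of 1 (Me3SiCl, imidazole, DMF) gives trimethyl{[(3S)-3,7-dimethylocta-1,6-dien-3-yl]oxy}silane F1. Ozonolysis limited to the trisubstituted alkene (O3, CH2Cl2, −78 °C; Me2S) gives (4S)-4-methyl-4-[(trimethylsilyl)oxy]hex-5-enal F2. Me3SiCl and Et3N in DMF at 80 °C give the trimethylsilyl enol ether F3. A second ozonolysis, selective for the enol ether, with NaBH4 work-up removes the former aldehyde carbon and gives (3S)-3-methyl-3-[(trimethylsilyl)oxy]pent-4-en-1-ol F4. I2, PPh3 and imidazole convert F4 into 5.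

Step 8 (nine-membered ring closure). A seven-membered ring from the carbinol vinyl group and the 1,1-disubstituted alkene, or oligomers, may win. The fallback sets out from 15 and comes back at 16, masking the competing alkene. mCPBA (1.0 equiv, NaHCO3, CH2Cl2, −20 °C) epoxidises the most electron-rich, 1,1-disubstituted alkene to (3S,4S)-3-[(3S)-3-hydroxy-3-methylpent-4-en-1-yl]-4-[2-(prop-2-en-1-yl)oxiran-2-yl]oxolan-2-one F5 (both oxirane epimers). Metathesis of F5 with the same catalyst can only join the allyl and carbinol vinyl groups and gives the spiro-epoxy lactone F6. Cp2TiCl (trivalent titanium, made from Cp2TiCl2 and Zn, THF, rt) deoxygenates the oxirane back to the exocyclic methylene, giving 16.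

Step 12 (proposed new cyclisation). Face exchange of the allyl complex may be slower than ring closure, so the product ratio would mirror the epoxide ratio; β-hydride loss or attack by the tertiary hydroxyl are further risks. The fallback uses known chemistry, sets out from 16 and comes back at 22; the quaternary centre is then set by C–C bond formation on the intact oxolane. Petasis methylenation (Cp2TiMe2, toluene, 65 °C) converts the lactone into the exocyclic enol ether (3aR,6Z,8S,10aS)-8-methyl-1,4-dimethylidene-3,3a,4,5,8,9,10,10a-octahydro-1H-cyclonona[c]furan-8-ol F7. DMDO (acetone/CH2Cl2, −78 °C) epoxidises only this enol ether, from the face opposite C10, to the spiro-epoxy acetal F8. Dienyllithium 19 (made as in step 10) and Me2AlCl give dimethyl[(1E)-4-methylpenta-1,3-dien-1-yl]alumane F9. F9 opens F8 at the acetal carbon with syn delivery, as in C-glycosidation of 1,2-anhydro sugars by organoalanes, and aqueous work-up gives 22.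

**Further compounds**
F1 | step 2 | trimethyl{[(3S)-3,7-dimethylocta-1,6-dien-3-yl]oxy}silane | CC(C)=CCC[C@](C)(O[Si](C)(C)C)C=C
F2 | step 2 | (4S)-4-methyl-4-[(trimethylsilyl)oxy]hex-5-enal | O=CCC[C@](C)(O[Si](C)(C)C)C=C
F3 | step 2 | trimethylsilyl enol ether of F2, trimethyl({(4S)-4-methyl-4-[(trimethylsilyl)oxy]hexa-1,5-dien-1-yl}oxy)silane (E/Z mixture) | C[Si](C)(C)OC=CC[C@](C)(O[Si](C)(C)C)C=C
F4 | step 2 | (3S)-3-methyl-3-[(trimethylsilyl)oxy]pent-4-en-1-ol | OCC[C@](C)(O[Si](C)(C)C)C=C
F5 | step 8 | (3S,4S)-3-[(3S)-3-hydroxy-3-methylpent-4-en-1-yl]-4-[2-(prop-2-en-1-yl)oxiran-2-yl]oxolan-2-one (both oxirane epimers) | O=C1[C@@H](CC[C@](C)(O)C=C)[C@H](C2(CC=C)CO2)CO1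
F6 | step 8 | spiro-epoxy lactone: 16 with the exocyclic methylene at C4 converted into a spiro-oxirane (both spiro epimers) | O1CC12C/C=C\[C@@](C)(O)CC[C@H]3[C@H]2COC3=O
F7 | step 12 | (3aR,6Z,8S,10aS)-8-methyl-1,4-dimethylidene-3,3a,4,5,8,9,10,10a-octahydro-1H-cyclonona[c]furan-8-ol | C=C1C/C=C\[C@@](C)(O)CC[C@H]2[C@H]1COC2=C
F8 | step 12 | spiro-epoxy acetal: F7 with the 1-methylidene converted into a spiro-oxirane, oxirane oxygen anti to C10 | C=C1C/C=C\[C@@](C)(O)CC[C@H]2[C@H]1CO[C@@]23CO3
F9 | step 12 | dimethyl[(1E)-4-methylpenta-1,3-dien-1-yl]alumane | C[Al](C)/C=C/C=C(C)C
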